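**The trap.** The easy error was to carry a molar rate from one run to the next, since the charges differ, so I looked first for what the runs share.

| setting | oak | cedar | flask |
|---|---|---|---|
| starting material | 1 M | 2.2 M | 1.5 M |
| gas phase | 200 mM (held) | 200 mM (held) | 200 mM (held) |
| free catalyst | 2.7 mM | 2.7 mM | 2.7 mM |
| remark | run made earlier | run made earlier |  |
| time |  |  | 5.0 h |

| run | time / h | product / % |
|---|---|---|
| oak | 0.500 | 5.1 |
| oak | 0.833 | 7.0 |
| oak | 1.50 | 11.6 |
| oak | 3.00 | 21.8 |
| oak | 6.00 | 34.9 |
| cedar | 1.33 | 11.5 |
| cedar | 2.50 | 18.7 |
| cedar | 4.00 | 26.8 |
| cedar | 5.00 | 34.8 |
| cedar | 6.00 | 37.5 |

(standard deviation of a reading: 1 percentage point)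

- at the start none of the gas is dissolved
- the numbers in the tables scatter with a standard deviation of 1 percentage point
- steps that have been proposed: gas phase <-> dissolved gas; starting material + dissolved gas + free catalyst -> free catalyst + product; dissolved gas + free catalyst -> spent catalyst

- epsilon: doubling the saturation concentration of gas phase, all else as stated
- gamma: doubling the amount of free catalyst, all else as stated
- delta: doubling the transfer coefficient of the gas phase, all else as stated

- the product standing at 5.0 h, as a percentage of the starting material charged
- the change that raises the amount of product at 5.0 h, in percent of the starting material charged most ("none" if none brings more than 2 percentage points) (epsilon / gamma / delta / none)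
- amount of product at 5.0 h, in percent of the starting material charged, after gamma

**Main step.** At 6.00 h the oak run stood at 34.9 % and the cedar run at 37.5 %, though cedar held 2.20 times the charge. So I took the main step as first order in starting material, pseudo-first-order while gas stays steady. I therefore worked with the dose: the negative logarithm of the fraction of starting material left. Oak reached 0.246 at 3.00 h. With unchanging catalyst the dose grows in proportion to time, so my first answer for the flask at 5.0 h was 0.410, or 33.6 % product.

**Dying catalyst.** The proposed step from dissolved gas and free catalyst to spent catalyst should bend that line. Oak's dose at 6.00 h was 0.429, which is 1.74 times its earlier dose. The second interval equals the first, so for a first-order fall the excess over one is the catalyst share still free at 3.00 h: a reading of 74.6 %. I put that fall back and went round once more. The flask's dose at 5.0 h came to 0.374, lower than the first answer, which means 31.2 % product.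

**The gas.** At 6.00 h cedar's reading stood no lower than oak's despite cedar's larger molar demand for gas, so I saw no transfer brake, left the dose as it was, and expected little from delta.

**The changes.** Doubling catalyst should keep the surviving share and double the dose, giving 52.7 %. Doubling saturation should speed both the main step and the death, which gives a dose of 0.603, or 45.3 %, less than gamma gives.

**The forecast.** It gave 32 %, gamma and 52 %, the same choice as mine with percentages close to mine but not the same, and said: “Gas transfer is therefore not limiting, and delta should do little.”

**The result.** The flask gave 31.8 %. Gamma brought 22 percentage points and reached 53.4 %, epsilon brought 14 points, and delta brought 0.049 points.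

    gas phase ⇌ dissolved gas, rate k1*(csat - [dissolved gas]) (kL = 140 /h)
    starting material + dissolved gas + free catalyst → free catalyst + product (k = 180 /M²/h)
    dissolved gas + free catalyst → spent catalyst (k = 0.490 /M/h)

**The neighbour.** The flask's 31.8 % is a dose of 0.383, beside the 0.374 I read from oak, and at 5.00 h the flask had 61.4 % of its catalyst free. The neighbour was charged with 0.0016 M of free catalyst, its time held. Scaling my dose by the catalyst ratio of 0.593 gave 0.222, or 19.9 % product. The neighbour stood at 20.3 %, with 61.4 % of its catalyst free.

Readings and results come from a simulation with constants of no real substance; the scatter is artificial.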